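**Strategy.** The target is a (4→6)-linked bis-flavan whose upper unit (rings A, B, C) is 2,3-trans-3,4-cis, an arrangement that a cationic ring closure would not favour. The plan closes ring C last, by forming the C4–C4a bond. It exploits three features: ring A carries its 7-OH para to C4a, so the ring A phenolate is a carbon nucleophile exactly at C4a; C4 is benzylic to ring D of the lower unit; and C3 bears oxygen. A cis-epoxide across C3–C4, tethered through the O1–C2 aryl ether, is opened 6-endo with inversion at C4, which sets C4 and releases the 3-OH in one operation. The precursor is an open-chain epoxy aryl ether carrying the intact lower flav-3-ene.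

Key step: step 11

Remark on the chemistry: the hands of the pybox ligand (step 3) and of BINOL (step 7) are to be assigned on model substrates so that the configurations drawn result; 3-[(tert-butyldimethylsilyl)oxy]phenol and the Ohira–Bestmann reagent are taken as commercial. Lower unit: ring D (benzo), ring E (catechol), ring F (pyran).

Step 1
Reactants: 1 3,4-bis(benzyloxy)benzaldehyde; 2 ethynylmagnesium bromide
Product: 3 rac-1-[3,4-bis(benzyloxy)phenyl]prop-2-yn-1-ol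
Conditions: THF, 0 °C to rt; then H2O
Reagents that add atoms: ethynylmagnesium bromide (2), C#C[Mg]Br
Why: Grignard 1,2-addition to an aryl aldehyde; the racemate suffices because step 3 is enantioconvergent.

Step 2
Reactants: 3 rac-1-[3,4-bis(benzyloxy)phenyl]prop-2-yn-1-ol; 4 acetic anhydride
Product: 5 rac-1-[3,4-bis(benzyloxy)phenyl]prop-2-yn-1-yl acetate
Conditions: Ac2O, Et3N, DMAP (cat.), CH2Cl2, 0 °C
Reagents that add atoms: acetic anhydride (4), CC(=O)OC(C)=O
Why: DMAP-catalysed O-acylation installs the leaving group for the propargylic substitution.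

Step 3
Reactants: 5 rac-1-[3,4-bis(benzyloxy)phenyl]prop-2-yn-1-yl acetate; 6 2,4-dihydroxybenzaldehyde
Product: 7 4-{[(1S)-1-[3,4-bis(benzyloxy)phenyl]prop-2-yn-1-yl]oxy}-2-hydroxybenzaldehyde
Conditions: Cu(OTf)·½C6H6 (5 mol %), chiral Me-pybox (10 mol %), i-Pr2NEt, MeOH, −10 °C
Reagents that add atoms: 2,4-dihydroxybenzaldehyde (6), O=Cc1ccc(O)cc1O
Why: Copper-catalysed enantioselective propargylic etherification through a planar copper allenylidene, so the pybox ligand alone should set the future C2 of ring F; the 4-OH reacts because the 2-OH is tied up in a hydrogen bond to the aldehyde.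

Step 4
Reactants: 7 4-{[(1S)-1-[3,4-bis(benzyloxy)phenyl]prop-2-yn-1-yl]oxy}-2-hydroxybenzaldehyde; 8 benzyl bromide
Product: 9 2-(benzyloxy)-4-{[(1S)-1-[3,4-bis(benzyloxy)phenyl]prop-2-yn-1-yl]oxy}benzaldehyde
Conditions: BnBr, K2CO3, DMF, 50 °C
Reagents that add atoms: benzyl bromide (8), BrCc1ccccc1
Why: Williamson etherification masks the ring D hydroxyl, which would otherwise open the later epoxide through an ortho-quinone methide.

Step 5
Reactants: 9 2-(benzyloxy)-4-{[(1S)-1-[3,4-bis(benzyloxy)phenyl]prop-2-yn-1-yl]oxy}benzaldehyde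
Product: 10 (2S)-7-(benzyloxy)-2-[3,4-bis(benzyloxy)phenyl]-2H-chromene-6-carbaldehyde
Conditions: Ph3PAuNTf2 (2 mol %), CH2Cl2, rt
Reagents that add atoms: none
Why: Gold-catalysed 6-endo-dig hydroarylation of an aryl propargyl ether should close ring F para to the benzyloxy group (the other ortho site lies between two oxygens) without breaking the C–O bond at the stereocentre.

Step 6
Reactants: 10 (2S)-7-(benzyloxy)-2-[3,4-bis(benzyloxy)phenyl]-2H-chromene-6-carbaldehyde; 11 dimethyl (1-diazo-2-oxopropyl)phosphonate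
Product: 12 (2S)-7-(benzyloxy)-2-[3,4-bis(benzyloxy)phenyl]-6-ethynyl-2H-chromene
Conditions: K2CO3, MeOH, rt
Reagents that add atoms: dimethyl (1-diazo-2-oxopropyl)phosphonate (11), CC(=O)C(=[N+]=[N-])P(=O)(OC)OC
Why: Ohira–Bestmann homologation turns the aldehyde carbon into the future C4 of the upper unit under mild base that the chromene tolerates.

Step 7
Reactants: 12 (2S)-7-(benzyloxy)-2-[3,4-bis(benzyloxy)phenyl]-6-ethynyl-2H-chromene; 1 3,4-bis(benzyloxy)benzaldehyde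
Product: 13 (1S)-1-[3,4-bis(benzyloxy)phenyl]-3-{(2S)-7-(benzyloxy)-2-[3,4-bis(benzyloxy)phenyl]-2H-chromen-6-yl}prop-2-yn-1-ol
Conditions: Et2Zn, Cy2NH, Et2O, rt; then (R)-BINOL (20 mol %), Ti(Oi-Pr)4 (50 mol %), aldehyde 1, rt
Reagents that add atoms: 3,4-bis(benzyloxy)benzaldehyde (1), O=Cc1ccc(OCc2ccccc2)c(OCc2ccccc2)c1
Why: BINOL–titanium-catalysed asymmetric alkynylzinc addition to an aryl aldehyde, in which the catalyst should set the carbinol centre, the remote stereocentre of 12 having no influence.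

Step 8
Reactants: 13 (1S)-1-[3,4-bis(benzyloxy)phenyl]-3-{(2S)-7-(benzyloxy)-2-[3,4-bis(benzyloxy)phenyl]-2H-chromen-6-yl}prop-2-yn-1-ol
Product: 14 (1R,2Z)-1-[3,4-bis(benzyloxy)phenyl]-3-{(2S)-7-(benzyloxy)-2-[3,4-bis(benzyloxy)phenyl]-2H-chromen-6-yl}prop-2-en-1-ol
Conditions: H2 (1 atm), Pd/CaCO3 poisoned with Pb(OAc)2 (Lindlar catalyst), quinoline, EtOAc, rt
Reagents that add atoms: none
Why: Lindlar semi-hydrogenation adds hydrogen syn to give the Z-alkene and should leave the benzyl ethers and the chromene double bond untouched.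

Step 9
Reactants: 14 (1R,2Z)-1-[3,4-bis(benzyloxy)phenyl]-3-{(2S)-7-(benzyloxy)-2-[3,4-bis(benzyloxy)phenyl]-2H-chromen-6-yl}prop-2-en-1-ol; 15 tert-butyl hydroperoxide
Product: 16 (S)-[3,4-bis(benzyloxy)phenyl][(2R,3S)-3-{(2S)-7-(benzyloxy)-2-[3,4-bis(benzyloxy)phenyl]-2H-chromen-6-yl}oxiran-2-yl]methanol (threo, cis-epoxide)
Conditions: VO(acac)2 (5 mol %), t-BuOOH (decane solution), toluene, 0 °C; filtration through Et3N-deactivated silica
Reagents that add atoms: tert-butyl hydroperoxide (15), CC(C)(C)OO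
Why: Hydroxyl-directed vanadium-catalysed epoxidation touches only the allylic-alcohol alkene; A(1,3) strain of the Z-alkene holds the carbinol C–H in the alkene plane, so oxygen should arrive on the face bearing the hydroxyl (threo) and the Z geometry becomes the cis-epoxide.

Step 10
Reactants: 16 threo cis-epoxy alcohol; 17 3-[(tert-butyldimethylsilyl)oxy]phenol
Product: 18 tert-butyl(3-{(R)-[3,4-bis(benzyloxy)phenyl][(2S,3S)-3-{(2S)-7-(benzyloxy)-2-[3,4-bis(benzyloxy)phenyl]-2H-chromen-6-yl}oxiran-2-yl]methoxy}phenoxy)dimethylsilane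
Conditions: PPh3, DIAD, toluene, 0 °C to rt
Reagents that add atoms: 3-[(tert-butyldimethylsilyl)oxy]phenol (17), CC(C)(C)[Si](C)(C)Oc1cccc(O)c1
Why: Mitsunobu etherification forms the O1–C2 bond with SN2 inversion, converting the threo carbinol into the (R)-configured C2 that the target needs; the adjacent epoxide oxygen disfavours ionisation.

Step 11
Reactants: 18 silyl-protected epoxy aryl ether
Product: 20 (2R,3S,4R)-4-{(2S)-7-(benzyloxy)-2-[3,4-bis(benzyloxy)phenyl]-2H-chromen-6-yl}-2-[3,4-bis(benzyloxy)phenyl]-3,4-dihydro-2H-chromene-3,7-diol (2,3-trans-3,4-cis), via tetrabutylammonium phenolate 19 (not isolated)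
Conditions: Bu4NF (1.1 equiv), THF/t-BuOH, 0 to 50 °C, 0.005 M; then AcOH
Reagents that add atoms: none
Why: Fluoride removes the silyl group and the ring A phenolate attacks through its para carbon (C4a, also ortho to O1) the benzylic epoxide carbon C4 from the side opposite the C4–O bond; the dienone formed tautomerises to the phenol and the epoxide oxygen becomes the 3-hydroxyl. The closest known reactions are the base-mediated intramolecular C-alkylation of phenols by tethered epoxides or sulfonates (phenolate Ar2-6 cyclialkylation) and the intramolecular Friedel–Crafts epoxy–arene cyclisation that gives 4-arylchroman-3-ols. The one ring formed, ring C, closes in the 6-endo-tet mode at the epoxide. C4 is set by SN2 inversion, so the cis-epoxide is translated into the 3,4-cis (2,4-trans) chroman, C3 keeps the epoxide oxygen with its configuration and C2 is untouched. The step needs attack at C4 rather than C3 (benzylic activation by ring D, the deactivating aryloxy group next to C3 and the strained five-membered alternative), at the para rather than the ortho carbon (the ortho carbon lies between two oxygens and the ammonium counter-ion cannot template it), and SN2 rather than SN1 behaviour (no acid is present, so the electron-rich ring D cannot ionise the epoxide and scramble C4).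

Step 12
Reactants: 20 upper chroman carrying the lower flav-3-ene; 21 N-methylmorpholine N-oxide
Product: 22 (2R,3S,4S)-7-(benzyloxy)-2-[3,4-bis(benzyloxy)phenyl]-6-{(2R,3S,4R)-2-[3,4-bis(benzyloxy)phenyl]-3,7-dihydroxy-3,4-dihydro-2H-chromen-4-yl}-3,4-dihydro-2H-chromene-3,4-diol
Conditions: OsO4 (5 mol %), NMO, acetone/H2O, 0 °C to rt
Reagents that add atoms: N-methylmorpholine N-oxide (21), C[N+]1([O-])CCOCC1; water, O
Why: Upjohn syn-dihydroxylation of the flav-3-ene double bond should occur on the face opposite the 2-aryl group, giving the 2,3-trans-3,4-cis diol of ring F.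

Step 13
Reactants: 22 pentabenzyl ether of the target
Product: 23 (2R,3S,4S)-2-(3,4-dihydroxyphenyl)-4-[(2R,3S,4S)-2-(3,4-dihydroxyphenyl)-3,4,7-trihydroxy-3,4-dihydro-2H-chromen-6-yl]-3,4-dihydro-2H-chromene-3,7-diol (target)
Conditions: H2 (1 atm), Pd/C (10 %), EtOAc/MeOH, pyridine (0.5 equiv), rt
Reagents that add atoms: none
Why: Hydrogenolysis of the five aryl benzyl ethers; amine-moderated palladium should cleave phenolic benzyl ethers much faster than the benzylic C4–OH of ring F or the C2–O1 bonds.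

**Compound list**

1 | 3,4-bis(benzyloxy)benzaldehyde | O=Cc1ccc(OCc2ccccc2)c(OCc2ccccc2)c1 | starting material
2 | ethynylmagnesium bromide | C#C[Mg]Br | starting material
3 | rac-1-[3,4-bis(benzyloxy)phenyl]prop-2-yn-1-ol | OC(C#C)c1ccc(OCc2ccccc2)c(OCc2ccccc2)c1 | intermediate
4 | acetic anhydride | CC(=O)OC(C)=O | starting material
5 | rac-1-[3,4-bis(benzyloxy)phenyl]prop-2-yn-1-yl acetate | CC(=O)OC(C#C)c1ccc(OCc2ccccc2)c(OCc2ccccc2)c1 | intermediate
6 | 2,4-dihydroxybenzaldehyde | O=Cc1ccc(O)cc1O | starting material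
7 | 4-{[(1S)-1-[3,4-bis(benzyloxy)phenyl]prop-2-yn-1-yl]oxy}-2-hydroxybenzaldehyde | O=Cc1ccc(O[C@H](c2ccc(OCc3ccccc3)c(OCc3ccccc3)c2)C#C)cc1O | intermediate
8 | benzyl bromide | BrCc1ccccc1 | starting material
9 | 2-(benzyloxy)-4-{[(1S)-1-[3,4-bis(benzyloxy)phenyl]prop-2-yn-1-yl]oxy}benzaldehyde | O=Cc1ccc(O[C@H](c2ccc(OCc3ccccc3)c(OCc3ccccc3)c2)C#C)cc1OCc1ccccc1 | intermediate
10 | (2S)-7-(benzyloxy)-2-[3,4-bis(benzyloxy)phenyl]-2H-chromene-6-carbaldehyde | O=Cc1cc2c(cc1OCc1ccccc1)O[C@H](c1ccc(OCc3ccccc3)c(OCc3ccccc3)c1)C=C2 | intermediate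
11 | dimethyl (1-diazo-2-oxopropyl)phosphonate | CC(=O)C(=[N+]=[N-])P(=O)(OC)OC | starting material
12 | (2S)-7-(benzyloxy)-2-[3,4-bis(benzyloxy)phenyl]-6-ethynyl-2H-chromene | C#Cc1cc2c(cc1OCc1ccccc1)O[C@H](c1ccc(OCc3ccccc3)c(OCc3ccccc3)c1)C=C2 | intermediate
13 | (1S)-1-[3,4-bis(benzyloxy)phenyl]-3-{(2S)-7-(benzyloxy)-2-[3,4-bis(benzyloxy)phenyl]-2H-chromen-6-yl}prop-2-yn-1-ol | O[C@@H](c1ccc(OCc2ccccc2)c(OCc2ccccc2)c1)C#Cc1cc2c(cc1OCc1ccccc1)O[C@H](c1ccc(OCc3ccccc3)c(OCc3ccccc3)c1)C=C2 | intermediate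
14 | (1R,2Z)-1-[3,4-bis(benzyloxy)phenyl]-3-{(2S)-7-(benzyloxy)-2-[3,4-bis(benzyloxy)phenyl]-2H-chromen-6-yl}prop-2-en-1-ol | O[C@@H](c1ccc(OCc2ccccc2)c(OCc2ccccc2)c1)/C=C\c1cc2c(cc1OCc1ccccc1)O[C@H](c1ccc(OCc3ccccc3)c(OCc3ccccc3)c1)C=C2 | intermediate
15 | tert-butyl hydroperoxide | CC(C)(C)OO | starting material
16 | (S)-[3,4-bis(benzyloxy)phenyl][(2R,3S)-3-{(2S)-7-(benzyloxy)-2-[3,4-bis(benzyloxy)phenyl]-2H-chromen-6-yl}oxiran-2-yl]methanol (threo, cis-epoxide) | O[C@@H](c1ccc(OCc2ccccc2)c(OCc2ccccc2)c1)[C@H]1O[C@H]1c1cc2c(cc1OCc1ccccc1)O[C@H](c1ccc(OCc3ccccc3)c(OCc3ccccc3)c1)C=C2 | intermediate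
17 | 3-[(tert-butyldimethylsilyl)oxy]phenol | CC(C)(C)[Si](C)(C)Oc1cccc(O)c1 | starting material
18 | tert-butyl(3-{(R)-[3,4-bis(benzyloxy)phenyl][(2S,3S)-3-{(2S)-7-(benzyloxy)-2-[3,4-bis(benzyloxy)phenyl]-2H-chromen-6-yl}oxiran-2-yl]methoxy}phenoxy)dimethylsilane (cis-epoxide) | CC(C)(C)[Si](C)(C)Oc1cccc(O[C@H](c2ccc(OCc3ccccc3)c(OCc3ccccc3)c2)[C@H]2O[C@H]2c2cc3c(cc2OCc2ccccc2)O[C@H](c2ccc(OCc4ccccc4)c(OCc4ccccc4)c2)C=C3)c1 | intermediate
19 | tetrabutylammonium phenolate of desilylated 18 (configuration as in 18) | CCCC[N+](CCCC)(CCCC)CCCC.[O-]c1cccc(O[C@H](c2ccc(OCc3ccccc3)c(OCc3ccccc3)c2)[C@H]2O[C@H]2c2cc3c(cc2OCc2ccccc2)O[C@H](c2ccc(OCc4ccccc4)c(OCc4ccccc4)c2)C=C3)c1 | intermediate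
20 | (2R,3S,4R)-4-{(2S)-7-(benzyloxy)-2-[3,4-bis(benzyloxy)phenyl]-2H-chromen-6-yl}-2-[3,4-bis(benzyloxy)phenyl]-3,4-dihydro-2H-chromene-3,7-diol (2,3-trans-3,4-cis) | Oc1ccc2c(c1)O[C@H](c1ccc(OCc3ccccc3)c(OCc3ccccc3)c1)[C@@H](O)[C@H]2c1cc2c(cc1OCc1ccccc1)O[C@H](c1ccc(OCc3ccccc3)c(OCc3ccccc3)c1)C=C2 | intermediate
21 | N-methylmorpholine N-oxide | C[N+]1([O-])CCOCC1 | starting material
22 | (2R,3S,4S)-7-(benzyloxy)-2-[3,4-bis(benzyloxy)phenyl]-6-{(2R,3S,4R)-2-[3,4-bis(benzyloxy)phenyl]-3,7-dihydroxy-3,4-dihydro-2H-chromen-4-yl}-3,4-dihydro-2H-chromene-3,4-diol | Oc1ccc2c(c1)O[C@H](c1ccc(OCc3ccccc3)c(OCc3ccccc3)c1)[C@@H](O)[C@H]2c1cc2c(cc1OCc1ccccc1)O[C@H](c1ccc(OCc3ccccc3)c(OCc3ccccc3)c1)[C@@H](O)[C@H]2O | intermediate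
23 | (2R,3S,4S)-2-(3,4-dihydroxyphenyl)-4-[(2R,3S,4S)-2-(3,4-dihydroxyphenyl)-3,4,7-trihydroxy-3,4-dihydro-2H-chromen-6-yl]-3,4-dihydro-2H-chromene-3,7-diol | Oc1ccc2c(c1)O[C@H](c1ccc(O)c(O)c1)[C@@H](O)[C@H]2c1cc2c(cc1O)O[C@H](c1ccc(O)c(O)c1)[C@@H](O)[C@H]2O | target

**Totals.** Total step count: 13. Longest linear sequence: 13 steps (from 1 to 23).

**Steps most likely to fail**

Step 11 (key step). The phenolate may be too weak a carbon nucleophile for an epoxide that has no electrophilic assistance, or it may attack through its ortho carbon; the epoxide would then persist or the 5-hydroxy regioisomer would form. The fallback sets out from 16 and returns at 23. Mitsunobu etherification of 16 with 5-(benzyloxy)-2-bromophenol (PPh3, DIAD, toluene) should give the bromoaryl cis-epoxy ether F1. Bromine–lithium exchange (t-BuLi, THF, −78 °C, then warming) places an aryllithium at the future C4a, which should open the epoxide at the benzylic carbon with inversion (Parham cyclisation) to the 7-O-benzyl 2,3-trans-3,4-cis chromanol F2. Upjohn dihydroxylation as in step 12 should give the diol F3, and hydrogenolysis as in step 13 then removes six benzyl groups to reach 23.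

Step 10. The electron-rich benzylic oxyphosphonium ion may ionise, eroding the inversion, or the phenol may open the neighbouring epoxide. The fallback sets out from 16 and returns at 18, and makes the C2–O1 bond without substitution at carbon. Dess–Martin oxidation (NaHCO3 buffer, CH2Cl2) should give the cis-epoxy ketone F4. Chelation-controlled reduction with Zn(BH4)2 (Et2O, −78 °C) should give the erythro epoxy alcohol F5, the carbinol epimer of 16. O-Arylation with retention, using [3-(tert-butyldimethylsilyloxy)phenyl](2,4,6-trimethoxyphenyl)iodonium tosylate and NaH in toluene, then delivers 18.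

Step 13. The activated benzylic C4–OH of ring F (or a C2–O1 bond) may be hydrogenolysed together with the benzyl ethers. The fallback sets out from 22 and returns at 23. All four free hydroxyls are silylated (TBSOTf, 2,6-lutidine, CH2Cl2, −40 °C) to the tetrakis-silyl ether F6. The benzyl ethers are then hydrogenolysed on this shielded substrate (H2, Pd/C, EtOAc) to the pentaphenol F7, and the silyl groups are removed with Bu4NF buffered by AcOH (THF, 0 °C) to give 23.

**Further compounds**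

F1 | step 11 | 4-(benzyloxy)-1-bromo-2-{(R)-[3,4-bis(benzyloxy)phenyl][(2S,3S)-3-{(2S)-7-(benzyloxy)-2-[3,4-bis(benzyloxy)phenyl]-2H-chromen-6-yl}oxiran-2-yl]methoxy}benzene | Brc1ccc(OCc2ccccc2)cc1O[C@H](c1ccc(OCc2ccccc2)c(OCc2ccccc2)c1)[C@H]1O[C@H]1c1cc2c(cc1OCc1ccccc1)O[C@H](c1ccc(OCc3ccccc3)c(OCc3ccccc3)c1)C=C2
F2 | step 11 | (2R,3S,4R)-7-(benzyloxy)-4-{(2S)-7-(benzyloxy)-2-[3,4-bis(benzyloxy)phenyl]-2H-chromen-6-yl}-2-[3,4-bis(benzyloxy)phenyl]-3,4-dihydro-2H-chromen-3-ol | C(c1ccccc1)Oc1ccc2c(c1)O[C@H](c1ccc(OCc3ccccc3)c(OCc3ccccc3)c1)[C@@H](O)[C@H]2c1cc2c(cc1OCc1ccccc1)O[C@H](c1ccc(OCc3ccccc3)c(OCc3ccccc3)c1)C=C2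
F3 | step 11 | 7-O-benzyl ether of 22 (configuration as in 22) | C(c1ccccc1)Oc1ccc2c(c1)O[C@H](c1ccc(OCc3ccccc3)c(OCc3ccccc3)c1)[C@@H](O)[C@H]2c1cc2c(cc1OCc1ccccc1)O[C@H](c1ccc(OCc3ccccc3)c(OCc3ccccc3)c1)[C@@H](O)[C@H]2O
F4 | step 10 | [3,4-bis(benzyloxy)phenyl][(2S,3S)-3-{(2S)-7-(benzyloxy)-2-[3,4-bis(benzyloxy)phenyl]-2H-chromen-6-yl}oxiran-2-yl]methanone (cis-epoxy ketone) | O=C(c1ccc(OCc2ccccc2)c(OCc2ccccc2)c1)[C@H]1O[C@H]1c1cc2c(cc1OCc1ccccc1)O[C@H](c1ccc(OCc3ccccc3)c(OCc3ccccc3)c1)C=C2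
F5 | step 10 | (R)-[3,4-bis(benzyloxy)phenyl][(2R,3S)-3-{(2S)-7-(benzyloxy)-2-[3,4-bis(benzyloxy)phenyl]-2H-chromen-6-yl}oxiran-2-yl]methanol (erythro, cis-epoxide) | O[C@H](c1ccc(OCc2ccccc2)c(OCc2ccccc2)c1)[C@H]1O[C@H]1c1cc2c(cc1OCc1ccccc1)O[C@H](c1ccc(OCc3ccccc3)c(OCc3ccccc3)c1)C=C2
F6 | step 13 | tetrakis(tert-butyldimethylsilyl) ether of 22 (silyl groups on O7 and O3 of the upper unit and on O3 and O4 of ring F; configuration as in 22) | CC(C)(C)[Si](C)(C)Oc1ccc2c(c1)O[C@H](c1ccc(OCc3ccccc3)c(OCc3ccccc3)c1)[C@@H](O[Si](C)(C)C(C)(C)C)[C@H]2c1cc2c(cc1OCc1ccccc1)O[C@H](c1ccc(OCc3ccccc3)c(OCc3ccccc3)c1)[C@@H](O[Si](C)(C)C(C)(C)C)[C@H]2O[Si](C)(C)C(C)(C)C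
F7 | step 13 | debenzylated F6 (five free phenols, four silyl ethers retained; configuration as in 22) | CC(C)(C)[Si](C)(C)Oc1ccc2c(c1)O[C@H](c1ccc(O)c(O)c1)[C@@H](O[Si](C)(C)C(C)(C)C)[C@H]2c1cc2c(cc1O)O[C@H](c1ccc(O)c(O)c1)[C@@H](O[Si](C)(C)C(C)(C)C)[C@H]2O[Si](C)(C)C(C)(C)C
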